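**Retrosynthetic overview**

1. The last disconnections are the O–Si bond and the primary ester C–O bond. They lead to syn-diol 11 and the silyl-protected Z acid 17, which is made from crotonaldehyde through (Z)-2-iodobut-2-en-1-ol so that the enoate geometry is fixed at the vinyl iodide stage.
2. The key disconnection is the bond between the carbinol carbon C1 and its 3,4-dimethoxyphenyl ring, cut together with the C2–CH2(cinnamyl) bond (C1 benzylic carbinol, C2 methine, C3 CH2O of the propane-1,3-diol unit). Both bonds are made in one three-component union of 3,4-dimethoxyphenyllithium, (E)-alkenylboronate 2 and cinnamyl acetate 5: an allylpalladium-triggered 1,2-shift of the aryl group from boron to C1, followed by C–B to C–OH oxidation in the same flask.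
3. The enabling feature is the vicinal pair C1(OH)(aryl)–C2(H)(CH2-cinnamyl) with C3H2–O on C2. It is the anti adduct of "aryl" and "cinnamyl" across the C1=C2 bond of an (E)-3-oxypropenylboronate whose boron marks the later C1–OH. The electron-rich 3,4-dimethoxyphenyl ring on C1 is the migrating group, and the E geometry translates into the syn (1S,2R) diol pattern.
4. No ring is formed in the route. Both benzene rings are bought, both stereocentres arise in step 4, and the E styrene and the Z enoate are carried in with defined geometry.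

Key step: step 4

Remark: which enantiomer of BINAP directs the allyl group to the required face in step 4 cannot be assigned in advance. The first experiment would show which one to use, and nothing else depends on the choice.

**Route**

Step 1
Reactants: 1 tert-butyldimethyl(prop-2-yn-1-yloxy)silane
Product: 2 (E)-tert-butyldimethyl{[3-(4,4,5,5-tetramethyl-1,3,2-dioxaborolan-2-yl)prop-2-en-1-yl]oxy}silane
Conditions: pinacolborane (1.1 equiv), Cp2Zr(H)Cl (5 mol %), Et3N (10 mol %), neat, 60 °C
Reagents that add atoms: pinacolborane, [H]B1OC(C)(C)C(C)(C)O1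
Why: Zirconocene-hydride-catalysed syn hydroboration of the terminal alkyne (hydrozirconation, then Zr-to-B exchange) should place boron on the terminal carbon and give only the E alkenylboronate, the silyl ether being inert.

Step 2
Reactants: 3 methyl (E)-3-(3,4-dimethoxyphenyl)prop-2-enoate
Product: 4 (E)-3-(3,4-dimethoxyphenyl)prop-2-en-1-ol
Conditions: i-Bu2AlH (2.5 equiv), CH2Cl2, −78 → 0 °C; aq. KNaC4H4O6 work-up
Reagents that add atoms: none
Why: 1,2-Reduction of the conjugated ester by i-Bu2AlH at low temperature should give the allylic alcohol without touching the E double bond.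

Step 3
Reactants: 4 (E)-3-(3,4-dimethoxyphenyl)prop-2-en-1-ol
Product: 5 (E)-3-(3,4-dimethoxyphenyl)prop-2-en-1-yl acetate
Conditions: Ac2O (1.5 equiv), pyridine, DMAP (5 mol %), CH2Cl2, 0 °C → rt
Reagents that add atoms: acetic anhydride, CC(=O)OC(C)=O
Why: DMAP-catalysed O-acetylation of the primary allylic alcohol should give the ionisable allylic acetate needed for π-allylpalladium formation.

Step 4
Reactants: 6 4-bromo-1,2-dimethoxybenzene; 2 (E)-alkenylboronate; 5 (E)-3-(3,4-dimethoxyphenyl)prop-2-en-1-yl acetate
Product: 10 (1S,2R,4E)-2-{[(tert-butyldimethylsilyl)oxy]methyl}-1,5-bis(3,4-dimethoxyphenyl)pent-4-en-1-ol, via (3,4-dimethoxyphenyl)lithium 7 (not isolated), via lithium aryl(alkenyl)boronate complex 8 (not isolated), via benzylic pinacol boronic ester 9 (not isolated)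
Conditions: 6, t-BuLi (2.0 equiv), Et2O/THF, −78 °C; 2 (1.1 equiv), −78 °C → rt; then 5 (1.2 equiv), Pd2(dba)3 (2.5 mol %), the appropriate enantiomer of BINAP (6 mol %), THF, rt; then 3 M aq. NaOH, 30% aq. H2O2, 0 °C → rt
Reagents that add atoms: hydrogen peroxide, OO
Why: Proposed new method: zerovalent palladium should ionise acetate 5 to the cationic complex [(BINAP)Pd(η3-1-arylallyl)]+, and the C1=C2 π bond of ate complex 8 should attack its unsubstituted CH2 terminus through C2 (the carbon β to boron) from outside the coordination sphere while the 3,4-dimethoxyphenyl group shifts from boron to C1 anti-periplanar to the new C2–C bond (electrophile-induced 1,2-metalate rearrangement), so that the aryl–C1 and C2–cinnamyl bonds arise in one anti addition across the alkene, after which alkaline H2O2 converts the C1–B bond of 9 into C1–OH with retention. The closest known reaction types are the palladium/BINAP-catalysed allylation-induced 1,2-boronate shift of indol-2-yl boronate complexes with allylic acetates, the iridium-catalysed allylation of acyclic alkenyl boronate complexes (branched allyl products) and the palladium-catalysed conjunctive cross-coupling of vinyl boronate complexes; the untested part is the combination of an acyclic β-substituted (E)-alkenyl boronate complex with a linear-selective allylpalladium electrophile. No ring is closed. The relative configuration of the two new stereocentres (syn hydroxyl/cinnamyl, 1S,2R in 10) is fixed by the E geometry of 2 together with the anti course of the addition, and the absolute configuration by the chiral bisphosphine on palladium, which has to direct the allyl terminus to the Si face of C2. The step needs attack at the CH2 end of the allyl unit (normal for soft nucleophiles on 1-arylallyl palladium complexes, and it keeps the styrene E), migration of the aryl group and not of a pinacol oxygen (carbon ligands migrate far faster), and metalate shift instead of direct aryl–allyl cross-coupling (disfavoured at a coordinatively saturated cationic bisphosphine complex, with 2 in slight excess so that no free aryllithium meets the acetate). The silyloxy group at C3 is too poor a leaving group for SN2′-type collapse of 8 or for ionisation by palladium, which is why the oxygen is carried as a silyl ether and not as the final ester.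

Step 5
Reactants: 10 (1S,2R,4E)-silyl ether alcohol
Product: 11 (1S,2R)-1-(3,4-dimethoxyphenyl)-2-[(E)-3-(3,4-dimethoxyphenyl)prop-2-en-1-yl]propane-1,3-diol
Conditions: Bu4NF (1.2 equiv), THF, 0 °C → rt
Reagents that add atoms: none
Why: Fluoride-induced cleavage of the primary silyl ether should free the 1,3-diol without affecting the stereocentres or the styrene.

Step 6
Reactants: 12 (E)-but-2-enal
Product: 13 (Z)-2-iodobut-2-enal
Conditions: I2 (1.5 equiv), K2CO3 (1.2 equiv), DMAP (0.2 equiv), THF/H2O (1:1), rt
Reagents that add atoms: iodine, II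
Why: Baylis–Hillman-type α-iodination of the enal (conjugate addition of DMAP, iodination of the enolate, E1cB loss of DMAP) should give the α-iodoenal as the Z isomer with methyl cis to iodine, as is established for this aldehyde.

Step 7
Reactants: 13 (Z)-2-iodobut-2-enal
Product: 14 (Z)-2-iodobut-2-en-1-ol
Conditions: NaBH4 (0.6 equiv), THF/H2O (9:1), 0 °C
Reagents that add atoms: none
Why: Chemoselective 1,2-reduction of the aldehyde by NaBH4 should leave the vinyl iodide and the alkene geometry untouched.

Step 8
Reactants: 14 (Z)-2-iodobut-2-en-1-ol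
Product: 15 tert-butyl{[(Z)-2-iodobut-2-en-1-yl]oxy}dimethylsilane
Conditions: TBSCl (1.2 equiv), imidazole (2 equiv), CH2Cl2, 0 °C → rt
Reagents that add atoms: tert-butyldimethylsilyl chloride, CC(C)(C)[Si](C)(C)Cl
Why: Imidazole-assisted silylation of the primary allylic alcohol masks the hydroxyl group for the organolithium step and the later acylation.

Step 9
Reactants: 15 tert-butyl{[(Z)-2-iodobut-2-en-1-yl]oxy}dimethylsilane
Product: 17 (Z)-2-{[(tert-butyldimethylsilyl)oxy]methyl}but-2-enoic acid, via vinyllithium 16 (not isolated)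
Conditions: t-BuLi (2.1 equiv), Et2O, −78 °C; CO2 (dry gas), −78 → 0 °C; then 0.5 M aq. HCl to pH 3, 0 °C
Reagents that add atoms: carbon dioxide, O=C=O
Why: Iodine–lithium exchange with t-BuLi at −78 °C proceeds with retention of alkene geometry and the configurationally stable vinyllithium is carboxylated by CO2, so the carboxyl group should take the place of iodine, cis to the methyl group (Z acid).

Step 10
Reactants: 17 (Z)-2-{[(tert-butyldimethylsilyl)oxy]methyl}but-2-enoic acid; 11 (1S,2R)-diol
Product: 19 (2R,4E)-2-[(S)-(3,4-dimethoxyphenyl)(hydroxy)methyl]-5-(3,4-dimethoxyphenyl)pent-4-en-1-yl (Z)-2-{[(tert-butyldimethylsilyl)oxy]methyl}but-2-enoate, via acid chloride 18 (not isolated)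
Conditions: 17 (1.15 equiv), 1-chloro-N,N,2-trimethylprop-1-en-1-amine (1.2 equiv), CH2Cl2, 0 °C; then added to 11, 2,4,6-collidine (3 equiv), CH2Cl2, −40 → 0 °C
Reagents that add atoms: none
Why: Acylation by the acid chloride made under neutral conditions (Ghosez reagent) with the hindered, non-nucleophilic base 2,4,6-collidine should favour the primary over the secondary benzylic hydroxyl group and avoids the nucleophilic DMAP-type catalysts that isomerise angelate-type Z enoyl donors to the E isomers.

Step 11
Reactants: 19 silyl-protected ester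
Product: 20 (2R,4E)-2-[(S)-(3,4-dimethoxyphenyl)(hydroxy)methyl]-5-(3,4-dimethoxyphenyl)pent-4-en-1-yl (Z)-2-(hydroxymethyl)but-2-enoate (CNP0417076.1)
Conditions: HF·pyridine, pyridine, THF, 0 °C → rt
Reagents that add atoms: none
Why: Buffered HF·pyridine should cleave the primary allylic silyl ether under mildly acidic, non-basic conditions, so that neither 1,3-acyl migration to the benzylic hydroxyl group nor ionisation of the electron-rich benzylic alcohol is expected.

**Compound list**

1 | tert-butyldimethyl(prop-2-yn-1-yloxy)silane | C#CCO[Si](C)(C)C(C)(C)C | starting material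
2 | (E)-tert-butyldimethyl{[3-(4,4,5,5-tetramethyl-1,3,2-dioxaborolan-2-yl)prop-2-en-1-yl]oxy}silane | CC(C)(C)[Si](C)(C)OC/C=C/B1OC(C)(C)C(C)(C)O1 | intermediate
3 | methyl (E)-3-(3,4-dimethoxyphenyl)prop-2-enoate | COC(=O)/C=C/c1ccc(OC)c(OC)c1 | starting material
4 | (E)-3-(3,4-dimethoxyphenyl)prop-2-en-1-ol | OC/C=C/c1ccc(OC)c(OC)c1 | intermediate
5 | (E)-3-(3,4-dimethoxyphenyl)prop-2-en-1-yl acetate | CC(=O)OC/C=C/c1ccc(OC)c(OC)c1 | intermediate
6 | 4-bromo-1,2-dimethoxybenzene | COc1ccc(Br)cc1OC | starting material
7 | (3,4-dimethoxyphenyl)lithium (not isolated) | [Li]c1ccc(OC)c(OC)c1 | intermediate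
8 | lithium (3,4-dimethoxyphenyl){(E)-3-[(tert-butyldimethylsilyl)oxy]prop-1-en-1-yl}(pinacolato)borate (not isolated) | [Li+].CC(C)(C)[Si](C)(C)OC/C=C/[B-]1(c2ccc(OC)c(OC)c2)OC(C)(C)C(C)(C)O1 | intermediate
9 | tert-butyl({(2S,4E)-2-[(S)-(3,4-dimethoxyphenyl)(4,4,5,5-tetramethyl-1,3,2-dioxaborolan-2-yl)methyl]-5-(3,4-dimethoxyphenyl)pent-4-en-1-yl}oxy)dimethylsilane (not isolated) | CC(C)(C)[Si](C)(C)OC[C@@H](C/C=C/c1ccc(OC)c(OC)c1)[C@H](B1OC(C)(C)C(C)(C)O1)c1ccc(OC)c(OC)c1 | intermediate
10 | (1S,2R,4E)-2-{[(tert-butyldimethylsilyl)oxy]methyl}-1,5-bis(3,4-dimethoxyphenyl)pent-4-en-1-ol | CC(C)(C)[Si](C)(C)OC[C@@H](C/C=C/c1ccc(OC)c(OC)c1)[C@H](O)c1ccc(OC)c(OC)c1 | intermediate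
11 | (1S,2R)-1-(3,4-dimethoxyphenyl)-2-[(E)-3-(3,4-dimethoxyphenyl)prop-2-en-1-yl]propane-1,3-diol | OC[C@@H](C/C=C/c1ccc(OC)c(OC)c1)[C@H](O)c1ccc(OC)c(OC)c1 | intermediate
12 | (E)-but-2-enal (crotonaldehyde) | C/C=C/C=O | starting material
13 | (Z)-2-iodobut-2-enal | C/C=C(\I)C=O | intermediate
14 | (Z)-2-iodobut-2-en-1-ol | C/C=C(\I)CO | intermediate
15 | tert-butyl{[(Z)-2-iodobut-2-en-1-yl]oxy}dimethylsilane | C/C=C(\I)CO[Si](C)(C)C(C)(C)C | intermediate
16 | {(E)-1-[(tert-butyldimethylsilyl)oxy]but-2-en-2-yl}lithium (not isolated; lithium cis to the methyl group) | C/C=C(\[Li])CO[Si](C)(C)C(C)(C)C | intermediate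
17 | (Z)-2-{[(tert-butyldimethylsilyl)oxy]methyl}but-2-enoic acid | C/C=C(/CO[Si](C)(C)C(C)(C)C)C(=O)O | intermediate
18 | (Z)-2-{[(tert-butyldimethylsilyl)oxy]methyl}but-2-enoyl chloride (not isolated) | C/C=C(/CO[Si](C)(C)C(C)(C)C)C(=O)Cl | intermediate
19 | (2R,4E)-2-[(S)-(3,4-dimethoxyphenyl)(hydroxy)methyl]-5-(3,4-dimethoxyphenyl)pent-4-en-1-yl (Z)-2-{[(tert-butyldimethylsilyl)oxy]methyl}but-2-enoate | C/C=C(/CO[Si](C)(C)C(C)(C)C)C(=O)OC[C@@H](C/C=C/c1ccc(OC)c(OC)c1)[C@H](O)c1ccc(OC)c(OC)c1 | intermediate
20 | (2R,4E)-2-[(S)-(3,4-dimethoxyphenyl)(hydroxy)methyl]-5-(3,4-dimethoxyphenyl)pent-4-en-1-yl (Z)-2-(hydroxymethyl)but-2-enoate | C/C=C(/CO)C(=O)OC[C@@H](C/C=C/c1ccc(OC)c(OC)c1)[C@H](O)c1ccc(OC)c(OC)c1 | target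

**Step count**

Total: 11 steps. Longest linear sequence: 6 steps (12 → 13 → 14 → 15 → 17 → 19 → 20; the branch 3 → 4 → 5 → 10 → 11 → 19 → 20 is equally long).

**Steps most likely to fail, with fallbacks**

Step 4 (proposed new method). The β-substituted, inductively deactivated alkenyl boronate complex may attack the stabilised 1-arylallyl palladium cation too slowly. The aryl group may be transferred to palladium instead (direct aryl–allyl coupling). The ligand may also discriminate the two alkene faces poorly. The fallback uses known chemistry, forms the same aryl–carbon bond by a 1,2-shift of the aryl group from boron to carbon, sets out from acetate 5 and returns at alcohol 10. Palladium-catalysed allylic alkylation of dimethyl malonate with 5 (NaH, Pd(PPh3)4, THF) should give dimethyl 2-[(E)-3-(3,4-dimethoxyphenyl)prop-2-en-1-yl]propanedioate F1. LiAlH4 reduction should give the prochiral 2-[(E)-3-(3,4-dimethoxyphenyl)prop-2-en-1-yl]propane-1,3-diol F2. Lipase-catalysed desymmetrisation (Burkholderia cepacia lipase with vinyl acetate, or enzymatic hydrolysis of the diacetate if the enzyme prefers the other arm) should give (2R,4E)-5-(3,4-dimethoxyphenyl)-2-(hydroxymethyl)pent-4-en-1-yl acetate F3. Silylation (TBSCl, imidazole) should give the silyl ether acetate F4, methanolysis (K2CO3, MeOH) the (2S)-silyl ether alcohol F5, and carbamoylation (N,N-diisopropylcarbamoyl chloride, Et3N, toluene, reflux) the N,N-diisopropylcarbamate F6. Deprotonation with s-BuLi and (+)-sparteine (Et2O, −78 °C) should remove the pro-R hydrogen of the OCH2 group and give the α-lithiated carbamate F7. Commercial 2-(3,4-dimethoxyphenyl)-4,4,5,5-tetramethyl-1,3,2-dioxaborolane should add with retention to give the boronate complex F8. On warming with MgBr2·OEt2 the aryl group should migrate from boron to carbon with inversion and loss of the carbamate, giving boronic ester 9, and NaOH/H2O2 should then give 10. Both stereocentres are then under enzyme and reagent control; the price is the longer sequence.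

Step 10. The Z enoyl donor may isomerise to the E isomer or lose its γ-proton to a vinylketene on activation, and the benzylic hydroxyl group may compete for the acyl group. The fallback keeps the benzylic oxygen masked as boron, sets out from boronic ester 9 (isolated from step 4 before the oxidation) and returns at ester 19. Acid-catalysed methanolysis of the silyl ether (camphorsulfonic acid, MeOH/CH2Cl2, 0 °C) should give (2S,4E)-2-[(S)-(3,4-dimethoxyphenyl)(4,4,5,5-tetramethyl-1,3,2-dioxaborolan-2-yl)methyl]-5-(3,4-dimethoxyphenyl)pent-4-en-1-ol F9, which has only one hydroxyl group. Mitsunobu esterification with acid 17 (PPh3, diisopropyl azodicarboxylate, THF, 0 °C), in which the carboxylate is the nucleophile and no activated acyl species is formed, should give the boronate ester F10. Oxidation of the C–B bond with NaBO3·4H2O (THF/H2O, rt) with retention should give 19.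

Step 9. The 2-lithio allylic silyl ether may lose silyloxide by β-elimination (allene formation) or suffer silyl migration from oxygen to carbon before it is carboxylated. The fallback replaces the organolithium by a palladium acyl, sets out from vinyl iodide 15 and returns at acid 17. Methoxycarbonylation (Pd(PPh3)4, CO 1 atm, Et3N, MeOH/DMF, 50 °C) should give, with retention of geometry, methyl (Z)-2-{[(tert-butyldimethylsilyl)oxy]methyl}but-2-enoate F11. Mild saponification (LiOH, THF/MeOH/H2O, 0 °C → rt, then acidification to pH 3) should give 17.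

**Further compounds**

F1 | step 4 | dimethyl 2-[(E)-3-(3,4-dimethoxyphenyl)prop-2-en-1-yl]propanedioate | COC(=O)C(C/C=C/c1ccc(OC)c(OC)c1)C(=O)OC
F2 | step 4 | 2-[(E)-3-(3,4-dimethoxyphenyl)prop-2-en-1-yl]propane-1,3-diol | OCC(CO)C/C=C/c1ccc(OC)c(OC)c1
F3 | step 4 | (2R,4E)-5-(3,4-dimethoxyphenyl)-2-(hydroxymethyl)pent-4-en-1-yl acetate | OC[C@@H](C/C=C/c1ccc(OC)c(OC)c1)COC(C)=O
F4 | step 4 | (2S,4E)-2-{[(tert-butyldimethylsilyl)oxy]methyl}-5-(3,4-dimethoxyphenyl)pent-4-en-1-yl acetate | CC(C)(C)[Si](C)(C)OC[C@@H](C/C=C/c1ccc(OC)c(OC)c1)COC(C)=O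
F5 | step 4 | (2S,4E)-2-{[(tert-butyldimethylsilyl)oxy]methyl}-5-(3,4-dimethoxyphenyl)pent-4-en-1-ol | CC(C)(C)[Si](C)(C)OC[C@@H](C/C=C/c1ccc(OC)c(OC)c1)CO
F6 | step 4 | (2S,4E)-2-{[(tert-butyldimethylsilyl)oxy]methyl}-5-(3,4-dimethoxyphenyl)pent-4-en-1-yl N,N-diisopropylcarbamate | CC(C)(C)[Si](C)(C)OC[C@@H](C/C=C/c1ccc(OC)c(OC)c1)COC(=O)N(C(C)C)C(C)C
F7 | step 4 | α-lithiated carbamate from F6 (lithium in the place of the pro-R hydrogen of the OCH2 group; not isolated) | CC(C)(C)[Si](C)(C)OC[C@@H](C/C=C/c1ccc(OC)c(OC)c1)[C@@H]([Li])OC(=O)N(C(C)C)C(C)C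
F8 | step 4 | lithium boronate complex of F7 with 2-(3,4-dimethoxyphenyl)-4,4,5,5-tetramethyl-1,3,2-dioxaborolane (boron in the place of lithium; not isolated) | [Li+].CC(C)(C)[Si](C)(C)OC[C@@H](C/C=C/c1ccc(OC)c(OC)c1)[C@@H]([B-]1(c2ccc(OC)c(OC)c2)OC(C)(C)C(C)(C)O1)OC(=O)N(C(C)C)C(C)C
F9 | step 10 | (2S,4E)-2-[(S)-(3,4-dimethoxyphenyl)(4,4,5,5-tetramethyl-1,3,2-dioxaborolan-2-yl)methyl]-5-(3,4-dimethoxyphenyl)pent-4-en-1-ol | OC[C@@H](C/C=C/c1ccc(OC)c(OC)c1)[C@H](B1OC(C)(C)C(C)(C)O1)c1ccc(OC)c(OC)c1
F10 | step 10 | (2S,4E)-2-[(S)-(3,4-dimethoxyphenyl)(4,4,5,5-tetramethyl-1,3,2-dioxaborolan-2-yl)methyl]-5-(3,4-dimethoxyphenyl)pent-4-en-1-yl (Z)-2-{[(tert-butyldimethylsilyl)oxy]methyl}but-2-enoate | C/C=C(/CO[Si](C)(C)C(C)(C)C)C(=O)OC[C@@H](C/C=C/c1ccc(OC)c(OC)c1)[C@H](B1OC(C)(C)C(C)(C)O1)c1ccc(OC)c(OC)c1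
F11 | step 9 | methyl (Z)-2-{[(tert-butyldimethylsilyl)oxy]methyl}but-2-enoate | C/C=C(/CO[Si](C)(C)C(C)(C)C)C(=O)OC
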